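## Retrosynthetic overview
1. Benzylic C–O bond, made last and setting the (S) centre. The target is cut into (Z)-4-acetoxy-2-methylbut-2-enoic acid, used as the O-nucleophile, and the para-quinone methide obtained by dehydrogenating the free 4-ethylphenol enone. No protecting groups are needed, and the acyl carbon of the Z-enoate is never activated.
2. Aryl–C(=O) bond. The o-hydroxyaryl enone comes from 4-ethylphenyl 3-methylbut-2-enoate by photo-Fries rearrangement, and that ester comes from 4-ethylphenol and 3-methylbut-2-enoyl chloride.
3. The acid comes from 3-methylfuran-2(5H)-one. Opening the lactone passes on the Z geometry, and O-acetylation follows.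
4. Rings: none is formed. The benzene ring is bought and the butenolide ring is opened.

Assumption: the sense of induction of the phosphoric acid in step 4 cannot be known beforehand. The two mirror images of the catalyst are equally available, and one calibration run settles the choice.

## Route

Step 1
Reactants: 1 4-ethylphenol; 2 3-methylbut-2-enoyl chloride (senecioyl chloride)
Product: 3 4-ethylphenyl 3-methylbut-2-enoate
Conditions: 2 M aq NaOH (1.3 equiv), Bu4NHSO4 (5 mol %), CH2Cl2, 0 °C, 30 min
Reagents that add atoms: none
Why: Phase-transfer Schotten–Baumann O-acylation of the phenoxide is fast and clean, and the amine-free medium avoids the vinylketene pathway that deconjugates senecioyl chloride; no stereocentre is involved.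

Step 2
Reactants: 3 4-ethylphenyl 3-methylbut-2-enoate
Product: 4 1-(5-ethyl-2-hydroxyphenyl)-3-methylbut-2-en-1-one
Conditions: hν (254 nm, low-pressure Hg lamp, quartz), degassed cyclohexane (0.02 M), 20 °C, stopped at about 90 % conversion
Reagents that add atoms: none
Why: Photo-Fries rearrangement: singlet-state homolysis of the ArO–C(O) bond gives a solvent-caged phenoxyl/acyl radical pair that recombines at the ortho carbon (para is blocked by the ethyl group), the chelated product is shielded from further photochemistry by excited-state proton transfer, and the neutral medium avoids the chromanone and 4,4-dimethyldihydrocoumarin that Lewis-acid Fries conditions give with senecioates; no stereocentre is involved.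

Step 3
Reactants: 5 3-methylfuran-2(5H)-one
Product: 7 (Z)-4-acetoxy-2-methylbut-2-enoic acid, via potassium (Z)-4-hydroxy-2-methylbut-2-enoate 6 (not isolated)
Conditions: KOH (1.00 equiv), MeOH/H2O, 0 °C to rt, evaporated and dried by toluene azeotrope in the same flask; then Ac2O (3 equiv), pyridine, 0 °C; then ice-water, cold 1 M HCl to pH 2, EtOAc
Reagents that add atoms: potassium hydroxide [K+].[OH-]; acetic anhydride CC(=O)OC(C)=O
Why: Lactone saponification hands the ring-locked Z geometry to the open hydroxy carboxylate, O-acetylation of the dry salt (the tactic expected to turn phthalide into 2-(acetoxymethyl)benzoic acid and butyrolactone into 4-acetoxybutanoic acid) caps the hydroxyl before any acid is present, and the capped acid can no longer relactonise when it is freed at pH 2; there is no stereocentre and the alkene geometry is retained.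

Step 4
Reactants: 4 1-(5-ethyl-2-hydroxyphenyl)-3-methylbut-2-en-1-one; 7 (Z)-4-acetoxy-2-methylbut-2-enoic acid (1.5 equiv)
Product: 9 (S)-1-[4-hydroxy-3-(3-methylbut-2-enoyl)phenyl]ethyl (Z)-4-acetoxy-2-methylbut-2-enoate, via para-quinone methide 8 (not isolated)
Conditions: DDQ (1.05 equiv), 3,3'-bis(triphenylsilyl)-1,1'-binaphthyl-2,2'-diyl hydrogen phosphate (10 mol %, the enantiomer found to give the (S)-ester), powdered 4 Å MS, CH2Cl2, −40 °C, 455 nm LED; cold filtration, brief aq NaHCO3 wash
Reagents that add atoms: none
Why: Proposed new method: excitation of DDQ and of its charge-transfer complex with 4 (the most easily oxidised donor in the flask) triggers electron transfer followed by loss of the phenolic proton and of a benzylic hydrogen atom to the reduced quinone, so the acyl-deactivated ethylphenol is dehydrogenated to para-quinone methide 8 at −40 °C, where ground-state hydride abstraction would need heating; the chiral phosphoric acid (chosen without benzylic C–H bonds) hydrogen-bonds the quinone methide carbonyl through P–OH and acid 7 through P=O, and this bridged heterodimer delivers the carboxyl oxygen to one face of the ethylidene carbon in an aromatising 1,6-addition that forms the benzylic C–O bond and sets the (S) centre under kinetic control, because a weak acid at low temperature cannot re-ionise the ester and the (Z)-enoyl carbonyl is never activated; the closest known reaction types are racemic DDQ benzylic acyloxylation of 4-alkylphenols and 4-alkylanisoles in acetic acid, phosphoric acid-catalysed asymmetric 1,6-addition of thioacids to para-quinone methides, and opening of epoxides by phosphoric acid/carboxylic acid heterodimers.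

## Compound list
1 | 4-ethylphenol | CCc1ccc(O)cc1 | starting material
2 | 3-methylbut-2-enoyl chloride | CC(C)=CC(=O)Cl | starting material
3 | 4-ethylphenyl 3-methylbut-2-enoate | CCc1ccc(OC(=O)C=C(C)C)cc1 | intermediate
4 | 1-(5-ethyl-2-hydroxyphenyl)-3-methylbut-2-en-1-one | CCc1ccc(O)c(C(=O)C=C(C)C)c1 | intermediate
5 | 3-methylfuran-2(5H)-one | CC1=CCOC1=O | starting material
6 | potassium (Z)-4-hydroxy-2-methylbut-2-enoate | OC/C=C(/C)C(=O)[O-].[K+] | intermediate
7 | (Z)-4-acetoxy-2-methylbut-2-enoic acid | CC(=O)OC/C=C(/C)C(=O)O | intermediate
8 | 4-ethylidene-2-(3-methylbut-2-enoyl)cyclohexa-2,5-dien-1-one (para-quinone methide, E/Z mixture at the ethylidene) | CC=C1C=CC(=O)C(C(=O)C=C(C)C)=C1 | intermediate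
9 | (S)-1-[4-hydroxy-3-(3-methylbut-2-enoyl)phenyl]ethyl (Z)-4-acetoxy-2-methylbut-2-enoate (CNP0194710.1) | CC(=O)OC/C=C(/C)C(=O)O[C@@H](C)c1ccc(O)c(C(=O)C=C(C)C)c1 | target

## Step count and risks
Total steps: 4, with no protecting groups. Longest linear sequence: 3 (steps 1, 2 and 4). Step 3 is the convergent branch.

**Step 4 (the new method)**
- Uncatalysed addition of 7, or addition promoted by the hydroquinone, to the very reactive unhindered 8 would lower the ee.
- The catalyst has to tell H from CH3 at a remote carbon.
- The two ethylidene isomers of 8 are no longer equivalent because of the acyl group.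
- 8 can tautomerise to the vinylphenol or be captured by the reduced quinone.
- The product can be oxidised a second time.
- Excited DDQ could isomerise the Z-enoate.

The fallback uses known chemistry, sets out from 4 (and uses 7) and comes back at 9. Compound 4 is oxidised with DDQ (2.2 equiv) in dioxane/water at reflux, the established benzylic oxidation of 4-alkylphenols, to 1-(5-acetyl-2-hydroxyphenyl)-3-methylbut-2-en-1-one F1. Noyori transfer hydrogenation with RuCl(p-cymene)[(S,S)-TsDPEN] in HCO2H/Et3N (5:2) reduces only the unchelated methyl ketone, since the chelated β,β-disubstituted enone is inert. This gives 1-{2-hydroxy-5-[(1S)-1-hydroxyethyl]phenyl}-3-methylbut-2-en-1-one F2. Separately, 7 is converted with 2,4,6-trichlorobenzoyl chloride/Et3N into (Z)-4-acetoxy-2-methylbut-2-enoic 2,4,6-trichlorobenzoic anhydride F3. After the ammonium salt is filtered off, F3 acylates the secondary alcohol of F2 in toluene at 70 °C without DMAP. This is the non-isomerising Yamaguchi-type protocol used for angelate esters. It gives 9 with retention at carbon, and the chelated phenol stays free.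

**Step 3**
The carboxylate can form a mixed anhydride with Ac2O and relactonise to 5 before the hydroxyl is capped. The fallback sets out from 6 and comes back at 7. It masks the carboxyl as a non-activated ester during the acetylation. The dry salt 6 is alkylated with 4-methoxybenzyl chloride in DMF to 4-methoxybenzyl (Z)-4-hydroxy-2-methylbut-2-enoate F4. F4 is acetylated at once (Ac2O, pyridine, 0 °C) to 4-methoxybenzyl (Z)-4-acetoxy-2-methylbut-2-enoate F5. The ester is then cleaved with TFA/anisole in CH2Cl2 at 0 °C to give 7.

**Step 2**
The yield may be moderate because cage escape returns 1, and the ester may photodeconjugate. The fallback sets out from 1 and comes back at 4, building the ketone by polar chemistry.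
- Ortho-formylation of 1 (MgCl2, Et3N, paraformaldehyde, MeCN, reflux) gives 5-ethyl-2-hydroxybenzaldehyde F6.
- Addition of 2-methylprop-1-enylmagnesium bromide (2.2 equiv, THF, 0 °C) gives racemic 4-ethyl-2-(1-hydroxy-3-methylbut-2-en-1-yl)phenol F7.
- Crude F7 is oxidised with MnO2 in CH2Cl2 at rt to 4.

## Further compounds
F1 | step 4 | 1-(5-acetyl-2-hydroxyphenyl)-3-methylbut-2-en-1-one | CC(=O)c1ccc(O)c(C(=O)C=C(C)C)c1
F2 | step 4 | 1-{2-hydroxy-5-[(1S)-1-hydroxyethyl]phenyl}-3-methylbut-2-en-1-one | O[C@@H](C)c1ccc(O)c(C(=O)C=C(C)C)c1
F3 | step 4 | (Z)-4-acetoxy-2-methylbut-2-enoic 2,4,6-trichlorobenzoic anhydride | CC(=O)OC/C=C(/C)C(=O)OC(=O)c1c(Cl)cc(Cl)cc1Cl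
F4 | step 3 | 4-methoxybenzyl (Z)-4-hydroxy-2-methylbut-2-enoate | OC/C=C(/C)C(=O)OCc1ccc(OC)cc1
F5 | step 3 | 4-methoxybenzyl (Z)-4-acetoxy-2-methylbut-2-enoate | CC(=O)OC/C=C(/C)C(=O)OCc1ccc(OC)cc1
F6 | step 2 | 5-ethyl-2-hydroxybenzaldehyde | CCc1ccc(O)c(C=O)c1
F7 | step 2 | 4-ethyl-2-(1-hydroxy-3-methylbut-2-en-1-yl)phenol (racemic) | CCc1ccc(O)c(C(O)C=C(C)C)c1
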